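The nonanone chain (C1 = carbonyl carbon, C9 = benzylic carbon of the phenol ring) is cut at C4–C5. The step exploits the C1 ketone on the 2,6-dimethoxyphenyl ring and its γ-carbon C4. C2, C3 and C4 are carried as a cyclopropane, so the precursor is a compact cyclopropyl aryl ketone. A nickel–terpyridine catalyst cleaves the strained C2–C4 bond and couples C4 with the C5 zinc reagent of a silyl-protected 5-(4-hydroxyphenyl)pentyl fragment, while Me3SiCl traps the enolate. One operation thus opens the temporary ring, forms the sp3–sp3 bond at the correct oxidation level and, after fluoride work-up, releases ketone and phenol.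

Key step: step 3

Remark: the target has no stereocentre, so no stereocontrol is needed. The four starting materials are taken as catalogue chemicals.

Step 1
Reactants: 1 1,3-dimethoxybenzene; 2 N-methoxy-N-methylcyclopropanecarboxamide
Product: 4 cyclopropyl(2,6-dimethoxyphenyl)methanone, via 2,6-dimethoxyphenyllithium 3 (not isolated)
Conditions: n-BuLi, THF, 0 °C to rt; then 2, −78 °C to rt; H2O
Reagents that add atoms: none
Why: In a directed ortho-metalation both methoxy groups steer n-BuLi to the shared C2 position, and the aryllithium acylates the amide through a chelated tetrahedral adduct that should stop at the ketone (Weinreb ketone synthesis).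

Step 2
Reactants: 5 (4-bromophenoxy)(tert-butyl)dimethylsilane; 6 1,5-dibromopentane
Product: 8 [4-(5-bromopentyl)phenoxy](tert-butyl)dimethylsilane, via aryl Grignard reagent 7 (not isolated)
Conditions: Mg, THF, reflux; then 6 (3 equiv), Li2CuCl4 (3 mol %), THF, 0 °C to rt
Reagents that add atoms: none
Why: Magnesium insertion leaves the aryl silyl ether intact, and the copper-catalysed Kochi-type coupling of the aryl Grignard reagent with a primary alkyl bromide should stop after one substitution because the symmetrical dibromide is used in threefold excess.

Step 3
Reactants: 4 cyclopropyl(2,6-dimethoxyphenyl)methanone; 8 [4-(5-bromopentyl)phenoxy](tert-butyl)dimethylsilane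
Product: 11 1-(2,6-dimethoxyphenyl)-9-(4-hydroxyphenyl)nonan-1-one, via alkylzinc bromide 9 (not isolated), via bis-silyl enol ether 10 (not isolated)
Conditions: (i) 8, Zn dust, I2 (5 mol %), DMA, 70 °C; (ii) 4, NiCl2·glyme (10 mol %), 2,2':6',2''-terpyridine (10 mol %), Me3SiCl, DMA/THF, rt; (iii) short extractive work-up, then crude extract, TBAF, AcOH, THF, rt
Reagents that add atoms: none
Why: Zinc inserts into the C–Br bond of 8 to give 9; the reduced (terpyridine)nickel species, assisted by Me3SiCl at the carbonyl oxygen, opens the cyclopropane of 4 at a bond proximal to the carbonyl (C2–C4) in a strain-releasing, concerted asynchronous C–C activation that gives a γ-nickelated silyl enol ether, and transmetalation with 9 followed by reductive elimination forms C4–C5 and delivers 10. The closest known reaction type is the nickel/terpyridine-catalysed ring-opening cross-coupling of cyclopropyl ketones with aryl-, alkenyl- and alkylzinc reagents and Me3SiCl (a net 1,3-difunctionalisation, formally a homo-conjugate addition), which also works for ketones without aryl conjugation and so should tolerate the twisted 2,6-dimethoxybenzoyl group. No ring is closed (one three-membered ring is opened) and no stereocentre is made; the enol ether geometry, expected Z, is erased in stage (iii). Regioselectivity is secured by the substrate, because only the two ring bonds from C2 overlap with the C=O π* orbital and in the unsubstituted ring they are equivalent, so either cleavage gives the same linear chain. Chemoselectivity rests on the low nucleophilicity of alkylzinc halides toward the hindered ketone and on the tridentate ligand, which leaves no free cis site for β-hydride elimination from the two primary alkyl groups on nickel. Buffered fluoride finally cleaves the Si–O bonds of the enol ether and of the aryl silyl ether, so ketone and phenol appear together.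

Compound list
1 | 1,3-dimethoxybenzene | COc1cccc(OC)c1 | starting material
2 | N-methoxy-N-methylcyclopropanecarboxamide | CON(C)C(=O)C1CC1 | starting material
3 | 2,6-dimethoxyphenyllithium | [Li]c1c(OC)cccc1OC | intermediate
4 | cyclopropyl(2,6-dimethoxyphenyl)methanone | COc1cccc(OC)c1C(=O)C1CC1 | intermediate
5 | (4-bromophenoxy)(tert-butyl)dimethylsilane | CC(C)(C)[Si](C)(C)Oc1ccc(Br)cc1 | starting material
6 | 1,5-dibromopentane | BrCCCCCBr | starting material
7 | {4-[(tert-butyldimethylsilyl)oxy]phenyl}magnesium bromide | CC(C)(C)[Si](C)(C)Oc1ccc([Mg]Br)cc1 | intermediate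
8 | [4-(5-bromopentyl)phenoxy](tert-butyl)dimethylsilane | CC(C)(C)[Si](C)(C)Oc1ccc(CCCCCBr)cc1 | intermediate
9 | (5-{4-[(tert-butyldimethylsilyl)oxy]phenyl}pentyl)zinc bromide | CC(C)(C)[Si](C)(C)Oc1ccc(CCCCC[Zn]Br)cc1 | intermediate
10 | (Z)-tert-butyl{4-[9-(2,6-dimethoxyphenyl)-9-(trimethylsilyloxy)non-8-en-1-yl]phenoxy}dimethylsilane | C[Si](C)(C)O/C(c1c(OC)cccc1OC)=C\CCCCCCCc1ccc(O[Si](C)(C)C(C)(C)C)cc1 | intermediate
11 | 1-(2,6-dimethoxyphenyl)-9-(4-hydroxyphenyl)nonan-1-one | COc1cccc(OC)c1C(=O)CCCCCCCCc1ccc(O)cc1 | target

Total step count: 3. Longest linear sequence: 2 steps (step 1 or step 2, then step 3).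

Steps most likely to fail

1. Step 3.
- Risk: C–C activation may be sluggish on the hindered, electron-rich and non-planar aryl ketone. Homocoupling and protonation of the zinc reagent could then outrun the cross-coupling.
- Fallback: ring opening and coupling are separated. Setting out from 4, Me3SiI (CH2Cl2, 0 °C, short contact so that the aryl methyl ethers are not touched) should silylate the carbonyl oxygen and deliver iodide to C4. This gives (Z)-{[1-(2,6-dimethoxyphenyl)-4-iodobut-1-en-1-yl]oxy}trimethylsilane F1.
- Return to the route: crude F1 is coupled with 9 in a palladium-catalysed alkyl–alkyl Negishi reaction (Pd2(dba)3, tricyclopentylphosphine, N-methylimidazole, THF/NMP, 80 °C). The fallback comes back to the route at 10, which is desilylated as in stage (iii) to 11. Premature loss of the enol silyl group would be harmless, since both forms converge on 11.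

2. Step 2.
- Risk: substitution may occur at both ends of the dibromide, and the aryl Grignard reagent may homocouple oxidatively. Removal of the excess dibromide could also be laborious.
- Fallback: setting out from 5, Sonogashira coupling with pent-4-yn-1-ol (Pd(PPh3)2Cl2, CuI, Et3N, 80 °C) should give 5-{4-[(tert-butyldimethylsilyl)oxy]phenyl}pent-4-yn-1-ol F2. Hydrogenation (H2, Pd/C, EtOAc) should give 5-{4-[(tert-butyldimethylsilyl)oxy]phenyl}pentan-1-ol F3.
- Return to the route: Appel bromination (CBr4, PPh3, CH2Cl2, 0 °C) comes back to the route at 8.

3. Step 1.
- Risk: the doubly ortho-substituted aryllithium may add slowly to the amide, with competing base-induced breakdown of the N-methoxy amide.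
- Fallback: setting out from 3 (made from 1 as in step 1), addition to the unhindered cyclopropanecarbaldehyde (THF, −78 °C) should give (±)-cyclopropyl(2,6-dimethoxyphenyl)methanol F4.
- Return to the route: F4 is oxidised under neutral conditions (Dess–Martin periodinane, NaHCO3, CH2Cl2), which avoids acid-induced cyclopropylcarbinyl ring opening. This comes back to the route at 4.

Further compounds
F1 | step 3 | (Z)-{[1-(2,6-dimethoxyphenyl)-4-iodobut-1-en-1-yl]oxy}trimethylsilane | C[Si](C)(C)O/C(c1c(OC)cccc1OC)=C\CCI
F2 | step 2 | 5-{4-[(tert-butyldimethylsilyl)oxy]phenyl}pent-4-yn-1-ol | CC(C)(C)[Si](C)(C)Oc1ccc(C#CCCCO)cc1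
F3 | step 2 | 5-{4-[(tert-butyldimethylsilyl)oxy]phenyl}pentan-1-ol | CC(C)(C)[Si](C)(C)Oc1ccc(CCCCCO)cc1
F4 | step 1 | (±)-cyclopropyl(2,6-dimethoxyphenyl)methanol | COc1cccc(OC)c1C(O)C1CC1
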